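Readings and results come from a simulation on assumed constants; noise was put on by code.

At late times a flask holds the target made minus the target since used, so start from the last readings of the earlier runs.

| flask | starting material | partner | temperature | remark | time |
|---|---|---|---|---|---|
| autumn | 6 mM | 5 equiv | 80 °C | run made earlier |  |
| midnight | 9 mM | 5 equiv | 92 °C | run made earlier |  |
| red | 12 mM | 5.00 equiv | 85 °C |  | 3.0 d |
| teal | 12 mM | 5.00 equiv |  | at 85 °C until 2.0 d, from then on at 100 °C | 3.0 d |
| ochre | 12 mM | 5.00 equiv | 100 °C |  | 3.0 d |

- autumn (time / h: target / %, starting material / %): 3.00: 0.7, 98.8; 6.00: 0, 98.8; 12.0: 1.4, 96.4; 25.0: 2.4, 94.3; 40.0: 3.7, 90.1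
- midnight (time / h: target / %, starting material / %): 3.00: 1.6, 96.4; 6.00: 2.6, 92.4; 12.0: 4.8, 85.7; 25.0: 9.5, 74.3; 40.0: 13.9, 61.9

(scatter of a reading: 0.5 percentage points)



- the flask with the highest amount of target, in percent of the starting material charged ("all alike" if they lie within 1.5 percentage points) (red / teal / ochre / all alike)
- final target, as a percentage of the starting material charged, in red
- final target, as a percentage of the starting material charged, in teal
- final target, as a percentage of the starting material charged, in ochre

Take the target found per starting material lost, s, the integral selectivity, from the last midnight reading: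

s = 0.365

The last autumn reading gives 0.374, so these readings show no drift. Suppose s holds in ochre, and bracket ochre by my own reckoning.

From above, complete loss of starting material allows 36.5%. To tighten this, take the pseudo-first-order constants of the two runs:

k(autumn) = 0.00261 h⁻¹
k(midnight) = 0.0120 h⁻¹

Stretching the same factor per degree from 92 °C to 100 °C gives:

k(ochre) = 0.0332 h⁻¹
upper bound = 33.1%

From below, ochre is hotter than midnight, and its c(partner) of 60.0 mM exceeds midnight's 45.0 mM. Its constant should therefore not fall below midnight's:

lower bound = 21.1%

The stretch above takes zero order in partner; first order moves k(ochre) to 0.0338 h⁻¹ and the top of the bracket to 33.3%. The stretch to 100 °C is an assumption of mine, so I keep midnight's constant as the floor.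

The forecast gives 16% for red, 25% for teal and 32% for ochre, so ochre leads. Its ochre value lies inside the bracket, near the top, and rests on this reading: “Target is a steady ~37% of starting material lost in both runs”.

The flasks give 16.2% in red, 21.7% in teal and 24.7% in ochre, so ochre leads.

    starting material + partner ⇌ target (K = 520 L mol⁻¹, k = 6.60 × 10⁻⁵ L mol⁻¹ s⁻¹, Ea = 104 kJ mol⁻¹, ΔH = −23.0 kJ mol⁻¹)
    starting material + partner → isomer of the product A (k = 1.60 × 10⁻⁵ L mol⁻¹ s⁻¹, Ea = 83.0 kJ mol⁻¹)
    starting material + partner → second isomer (k = 7.90 × 10⁻⁵ L mol⁻¹ s⁻¹, Ea = 108 kJ mol⁻¹)
    target ⇌ isomer of the product B (K = 0.580, k = 4.80 × 10⁻⁶ s⁻¹, Ea = 120 kJ mol⁻¹, ΔH = 21.0 kJ mol⁻¹)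
    (constants at 100 °C)

Ochre lies inside the bracket, 7.3 percentage points below the forecast. There, s applied to the starting material lost gives 32.3%, while the share found is 0.279, less than s. In ochre, target is made 3.52 times faster than it is used at 0.745 d. By 3.00 d that lead has shrunk to 1.31 times. In the neighbouring flask, like ochre but with 4.8 mM of starting material, s on the part lost gives 22.0%, and 17.5% stands there.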